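**Retrosynthetic overview**
- Last C–C disconnection: the axis from C2 of the central unit B to C4 of unit C. It is made by Suzuki–Miyaura coupling of a unit B 2-triflate and a 4-(benzyloxy)-5-methoxy-1-naphthylboronate. The benzyl ethers come off last.
- The triflate oxygen is the second oxygen of an ortho-quinone. The A–B binaphthyl catechol is the redox isomer of a 4-(1-oxotetralin-2-yl)-1,2-naphthoquinone.
- Key disconnection: the unit A C2–unit B C4 bond. It is made by intermolecular Michael addition of the tert-butyl β-keto ester of 8-methoxy-1-tetralone to C4 of 8-methoxy-1,2-naphthoquinone.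
- No carbocycle is built. Unit A comes from 1-tetralone, and units B and C come from 1,8-dihydroxynaphthalene. The only ring event is aromatisation of the saturated ring of unit A directly after the key step.

Assumption: the SMILES has no stereocentre and no stereodescriptor. Both biaryl axes are flanked only by OH, H, H and one peri C–H, so they rotate at room temperature, and the target is made as this one stereochemically unfixed species.

**Step 1**
Reactants: 1 1-tetralone
Product: 3 8-hydroxy-3,4-dihydronaphthalen-1(2H)-one, via aryl trifluoroacetate 2 (not isolated)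
Conditions: Pd(OCOCF3)2 (5 mol %), PhI(OCOCF3)2 (2 equiv), ClCH2CH2Cl, 80 °C; aqueous work-up
Reagents that add atoms: [bis(trifluoroacetoxy)iodo]benzene, FC(F)(F)C(=O)OI(OC(=O)C(F)(F)F)c1ccccc1
Why: In this ketone-directed ortho C–H oxygenation the carbonyl guides divalent palladium into the only reachable C8–H bond, the trivalent-iodine oxidant triggers C–O reductive elimination to 2, and 2 hydrolyses on work-up; no stereocentre is formed.

**Step 2**
Reactants: 3 8-hydroxy-3,4-dihydronaphthalen-1(2H)-one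
Product: 4 8-methoxy-3,4-dihydronaphthalen-1(2H)-one
Conditions: MeI (1.5 equiv), K2CO3 (2 equiv), DMF, 40 °C
Reagents that add atoms: iodomethane, IC
Why: This is a Williamson ether synthesis (SN2 on MeI), and warm DMF overcomes the O–H···O=C hydrogen bond of the phenol.

**Step 3**
Reactants: 4 8-methoxy-3,4-dihydronaphthalen-1(2H)-one
Product: 5 methyl 8-methoxy-1-oxo-1,2,3,4-tetrahydronaphthalene-2-carboxylate (racemic)
Conditions: NaH (2.5 equiv), (MeO)2CO (5 equiv), THF, reflux; AcOH quench
Reagents that add atoms: dimethyl carbonate, COC(=O)OC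
Why: This crossed Claisen condensation acylates the only enolisable position and is driven by deprotonation of the β-keto ester; the C2 centre is racemic and configurationally labile.

**Step 4**
Reactants: 5 methyl 8-methoxy-1-oxo-1,2,3,4-tetrahydronaphthalene-2-carboxylate
Product: 6 tert-butyl 8-methoxy-1-oxo-1,2,3,4-tetrahydronaphthalene-2-carboxylate (racemic)
Conditions: t-BuOH (10 equiv), Bu2SnO (10 mol %), toluene, reflux, MeOH removed over 4 Å MS
Reagents that add atoms: tert-butanol, CC(C)(C)O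
Why: This tin-catalysed transesterification of a β-keto ester is pulled to completion by removal of methanol and installs an ester that later leaves under acid alone.

**Step 5**
Reactants: 7 naphthalene-1,8-diol
Product: 8 8-methoxynaphthalen-1-ol
Conditions: MeI (1.05 equiv), K2CO3 (1.1 equiv), acetone, reflux
Reagents that add atoms: iodomethane, IC
Why: This Williamson mono-O-methylation stops after one alkylation because the remaining OH is hydrogen-bonded to the new peri OMe and is much less acidic.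

**Step 6**
Reactants: 8 8-methoxynaphthalen-1-ol
Product: 9 8-methoxynaphthalene-1,2-dione
Conditions: IBX (1.1 equiv), DMF, rt, dark
Reagents that add atoms: 2-iodoxybenzoic acid (IBX), OI1(=O)OC(=O)c2ccccc12
Why: In this IBX ortho-oxygenation of a phenol the naphthol binds to pentavalent iodine and oxygen is delivered intramolecularly to the only free ortho carbon (C2), giving the ortho-quinone rather than the para-quinone.

**Step 7 (key step)**
Reactants: 6 tert-butyl 8-methoxy-1-oxo-1,2,3,4-tetrahydronaphthalene-2-carboxylate; 9 8-methoxynaphthalene-1,2-dione (1.2 equiv)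
Product: 11 tert-butyl 8-methoxy-2-(5-methoxy-3,4-dioxo-3,4-dihydronaphthalen-1-yl)-1-oxo-1,2,3,4-tetrahydronaphthalene-2-carboxylate (racemic), via catechol adduct 10 (not isolated)
Conditions: DABCO (20 mol %), CH2Cl2, −20 °C to rt, Ar; then Ag2O (1.5 equiv), Na2SO4, rt
Reagents that add atoms: none
Why: In this intermolecular Michael addition the soft β-keto ester enolate attacks C4, the only β-carbon of the C2=O/C3=C4 enone of a 1,2-naphthoquinone, tautomerisation to catechol 10 makes it irreversible, and Ag2O restores the quinone level; the new quaternary stereocentre is racemic and is erased in step 8.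

**Step 8**
Reactants: 11 tert-butyl 8-methoxy-2-(5-methoxy-3,4-dioxo-3,4-dihydronaphthalen-1-yl)-1-oxo-1,2,3,4-tetrahydronaphthalene-2-carboxylate
Product: 14 4-(1-hydroxy-8-methoxynaphthalen-2-yl)-8-methoxynaphthalene-1,2-diol, via keto acid 12 (not isolated), via quinonyl tetralone 13 (not isolated)
Conditions: TsOH·H2O (0.2 equiv), toluene, 90 °C, Ar purge; then DABCO (0.5 equiv), rt
Reagents that add atoms: none
Why: E1 acidolysis of the tert-butyl ester and β-keto acid decarboxylation give 13, which is an isomer of 14 and reaches it by proton shifts alone (ortho-quinone to para-quinone methide to vinylogous enone to naphthol), so the quinone serves as internal oxidant for ring A and the stereocentre disappears.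

**Step 9**
Reactants: 14 4-(1-hydroxy-8-methoxynaphthalen-2-yl)-8-methoxynaphthalene-1,2-diol
Product: 15 1-hydroxy-4-(1-hydroxy-8-methoxynaphthalen-2-yl)-8-methoxynaphthalen-2-yl trifluoromethanesulfonate
Conditions: PhNTf2 (1.0 equiv), Et3N (1.2 equiv), CH2Cl2, 0 °C to rt, Ar
Reagents that add atoms: N-phenylbis(trifluoromethanesulfonimide), FC(F)(F)S(=O)(=O)N(c1ccccc1)S(=O)(=O)C(F)(F)F
Why: This O-sulfonylation is chemoselective because the C2–OH of unit B is the only hydroxyl without a peri OMe hydrogen-bond partner and the least hindered and most acidic one, so the mild bulky triflyl donor reacts there.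

**Step 10**
Reactants: 15 1-hydroxy-4-(1-hydroxy-8-methoxynaphthalen-2-yl)-8-methoxynaphthalen-2-yl trifluoromethanesulfonate
Product: 16 1-(benzyloxy)-4-[1-(benzyloxy)-8-methoxynaphthalen-2-yl]-8-methoxynaphthalen-2-yl trifluoromethanesulfonate
Conditions: BnBr (3 equiv), Cs2CO3 (3 equiv), DMF, rt to 40 °C
Reagents that add atoms: benzyl bromide, BrCc1ccccc1
Why: This double Williamson etherification uses caesium naphtholates in DMF, which O-alkylate even when hindered, and the aryl triflate is inert at this temperature.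

**Step 11**
Reactants: 8 8-methoxynaphthalen-1-ol
Product: 17 4-bromo-8-methoxynaphthalen-1-ol
Conditions: NBS (1.0 equiv), MeCN, −20 to 0 °C
Reagents that add atoms: N-bromosuccinimide, O=C1CCC(=O)N1Br
Why: This electrophilic aromatic bromination goes to the OH-bearing ring, which is the more activated one, NBS in MeCN is para-selective for naphthols, and the O–H···OMe bond suppresses OH-guided ortho delivery.

**Step 12**
Reactants: 17 4-bromo-8-methoxynaphthalen-1-ol
Product: 18 1-(benzyloxy)-4-bromo-8-methoxynaphthalene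
Conditions: BnBr (1.2 equiv), K2CO3 (2 equiv), DMF, 50 °C
Reagents that add atoms: benzyl bromide, BrCc1ccccc1
Why: This Williamson ether synthesis uses the same protecting group as in 16, so a single final deprotection suffices.

**Step 13**
Reactants: 18 1-(benzyloxy)-4-bromo-8-methoxynaphthalene
Product: 19 2-[4-(benzyloxy)-5-methoxynaphthalen-1-yl]-4,4,5,5-tetramethyl-1,3,2-dioxaborolane
Conditions: B2pin2 (1.2 equiv), PdCl2(dppf) (3 mol %), KOAc (3 equiv), 1,4-dioxane, 90 °C
Reagents that add atoms: bis(pinacolato)diboron, CC1(C)OB(OC1(C)C)B1OC(C)(C)C(C)(C)O1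
Why: Miyaura borylation converts the single C–Br bond into a pinacol boronate, which resists protodeboronation better than the free electron-rich boronic acid.

**Step 14**
Reactants: 16 1-(benzyloxy)-4-[1-(benzyloxy)-8-methoxynaphthalen-2-yl]-8-methoxynaphthalen-2-yl trifluoromethanesulfonate; 19 2-[4-(benzyloxy)-5-methoxynaphthalen-1-yl]-4,4,5,5-tetramethyl-1,3,2-dioxaborolane (1.4 equiv)
Product: 20 1-(benzyloxy)-4-[1-(benzyloxy)-8-methoxynaphthalen-2-yl]-2-[4-(benzyloxy)-5-methoxynaphthalen-1-yl]-8-methoxynaphthalene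
Conditions: Pd(OAc)2 (5 mol %), SPhos (10 mol %), K3PO4 (3 equiv), toluene/H2O 10:1, 90 °C
Reagents that add atoms: none
Why: In this Suzuki–Miyaura coupling zerovalent palladium/SPhos inserts into the only C–OTf bond and tolerates the ortho OBn and peri C–H, and the new axis is not configurationally stable, so no stereoisomers arise.

**Step 15**
Reactants: 20 1-(benzyloxy)-4-[1-(benzyloxy)-8-methoxynaphthalen-2-yl]-2-[4-(benzyloxy)-5-methoxynaphthalen-1-yl]-8-methoxynaphthalene
Product: 21 4-(1-hydroxy-8-methoxynaphthalen-2-yl)-2-(4-hydroxy-5-methoxynaphthalen-1-yl)-8-methoxynaphthalen-1-ol (target)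
Conditions: H2 (1 atm), Pd/C (10 wt %), THF/MeOH 1:1, rt; work-up under Ar
Reagents that add atoms: none
Why: Catalytic hydrogenolysis cleaves the three benzylic C–O bonds under neutral conditions that leave the methyl ethers, the naphthalene rings and the oxidation-sensitive naphthols untouched.

**Compound list**
1 | 1-tetralone (3,4-dihydronaphthalen-1(2H)-one) | O=C1CCCc2ccccc12 | starting material
2 | 8-oxo-5,6,7,8-tetrahydronaphthalen-1-yl trifluoroacetate | O=C1CCCc2cccc(OC(=O)C(F)(F)F)c12 | intermediate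
3 | 8-hydroxy-3,4-dihydronaphthalen-1(2H)-one | O=C1CCCc2cccc(O)c12 | intermediate
4 | 8-methoxy-3,4-dihydronaphthalen-1(2H)-one | COc1cccc2CCCC(=O)c12 | intermediate
5 | methyl 8-methoxy-1-oxo-1,2,3,4-tetrahydronaphthalene-2-carboxylate (racemic) | COC(=O)C1CCc2cccc(OC)c2C1=O | intermediate
6 | tert-butyl 8-methoxy-1-oxo-1,2,3,4-tetrahydronaphthalene-2-carboxylate (racemic) | CC(C)(C)OC(=O)C1CCc2cccc(OC)c2C1=O | intermediate
7 | naphthalene-1,8-diol | Oc1cccc2cccc(O)c12 | starting material
8 | 8-methoxynaphthalen-1-ol | COc1cccc2cccc(O)c12 | intermediate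
9 | 8-methoxynaphthalene-1,2-dione | COc1cccc2C=CC(=O)C(=O)c12 | intermediate
10 | tert-butyl 2-(3,4-dihydroxy-5-methoxynaphthalen-1-yl)-8-methoxy-1-oxo-1,2,3,4-tetrahydronaphthalene-2-carboxylate (racemic) | CC(C)(C)OC(=O)C1(CCc2cccc(OC)c2C1=O)c3cc(O)c(O)c4c(OC)cccc34 | intermediate
11 | tert-butyl 8-methoxy-2-(5-methoxy-3,4-dioxo-3,4-dihydronaphthalen-1-yl)-1-oxo-1,2,3,4-tetrahydronaphthalene-2-carboxylate (racemic) | CC(C)(C)OC(=O)C1(CCc2cccc(OC)c2C1=O)C3=CC(=O)C(=O)c4c(OC)cccc34 | intermediate
12 | 8-methoxy-2-(5-methoxy-3,4-dioxo-3,4-dihydronaphthalen-1-yl)-1-oxo-1,2,3,4-tetrahydronaphthalene-2-carboxylic acid (racemic) | OC(=O)C1(CCc2cccc(OC)c2C1=O)C3=CC(=O)C(=O)c4c(OC)cccc34 | intermediate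
13 | 8-methoxy-4-(8-methoxy-1-oxo-1,2,3,4-tetrahydronaphthalen-2-yl)naphthalene-1,2-dione (racemic) | COc1cccc2CCC(C(=O)c12)C3=CC(=O)C(=O)c4c(OC)cccc34 | intermediate
14 | 4-(1-hydroxy-8-methoxynaphthalen-2-yl)-8-methoxynaphthalene-1,2-diol | COc1cccc2ccc(-c3cc(O)c(O)c4c(OC)cccc34)c(O)c12 | intermediate
15 | 1-hydroxy-4-(1-hydroxy-8-methoxynaphthalen-2-yl)-8-methoxynaphthalen-2-yl trifluoromethanesulfonate | COc1cccc2ccc(-c3cc(OS(=O)(=O)C(F)(F)F)c(O)c4c(OC)cccc34)c(O)c12 | intermediate
16 | 1-(benzyloxy)-4-[1-(benzyloxy)-8-methoxynaphthalen-2-yl]-8-methoxynaphthalen-2-yl trifluoromethanesulfonate | COc1cccc2ccc(-c3cc(OS(=O)(=O)C(F)(F)F)c(OCc5ccccc5)c4c(OC)cccc34)c(OCc6ccccc6)c12 | intermediate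
17 | 4-bromo-8-methoxynaphthalen-1-ol | COc1cccc2c(Br)ccc(O)c12 | intermediate
18 | 1-(benzyloxy)-4-bromo-8-methoxynaphthalene | COc1cccc2c(Br)ccc(OCc3ccccc3)c12 | intermediate
19 | 2-[4-(benzyloxy)-5-methoxynaphthalen-1-yl]-4,4,5,5-tetramethyl-1,3,2-dioxaborolane | COc1cccc2c(B3OC(C)(C)C(C)(C)O3)ccc(OCc3ccccc3)c12 | intermediate
20 | 1-(benzyloxy)-4-[1-(benzyloxy)-8-methoxynaphthalen-2-yl]-2-[4-(benzyloxy)-5-methoxynaphthalen-1-yl]-8-methoxynaphthalene | COc1cccc2ccc(-c3cc(-c4ccc(OCc6ccccc6)c5c(OC)cccc45)c(OCc6ccccc6)c4c(OC)cccc34)c(OCc6ccccc6)c12 | intermediate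
21 | 4-(1-hydroxy-8-methoxynaphthalen-2-yl)-2-(4-hydroxy-5-methoxynaphthalen-1-yl)-8-methoxynaphthalen-1-ol (CNP0493720.0) | COc1cccc2ccc(-c3cc(-c4ccc(O)c5c(OC)cccc45)c(O)c4c(OC)cccc34)c(O)c12 | target

**Step count**
- Total steps: 15.
- Longest linear sequence: 10 (steps 1, 2, 3, 4, 7, 8, 9, 10, 14, 15).

**Three steps most likely to fail**

**Step 7.** The Michael addition builds a quaternary carbon next to a peri C–H, and quinone 9 is base-sensitive.
The fallback sets out from 4 and comes back at 14.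
- Ketone 4 is converted by TMSOTf/Et3N into the silyl enol ether [(8-methoxy-3,4-dihydronaphthalen-1-yl)oxy]trimethylsilane F1.
- F1 adds to C4 of 9 in a Sc(OTf)3-catalysed Mukaiyama–Michael reaction (CH2Cl2/MeCN, −40 °C). This forms only a tertiary carbon and needs no base.
- Desilylation gives 2-(3,4-dihydroxy-5-methoxynaphthalen-1-yl)-8-methoxy-3,4-dihydronaphthalen-1(2H)-one F2.
- Ag2O oxidises F2 to 13, and DABCO isomerises 13 to 14.
- The ester and steps 3 and 4 then become unnecessary.

**Step 8.** The acidolysis may tert-butylate the electron-rich product, or the proton-shift cascade may stall or give mixtures.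
The fallback sets out from 11 and comes back at 14. It separates ester removal from the redox change.
- Na2S2O4 (EtOAc/H2O) reduces 11 to 10.
- BnBr/K2CO3 in DMF gives tert-butyl 2-[3,4-bis(benzyloxy)-5-methoxynaphthalen-1-yl]-8-methoxy-1-oxo-1,2,3,4-tetrahydronaphthalene-2-carboxylate F3.
- TsOH in hot toluene removes the ester and gives 2-[3,4-bis(benzyloxy)-5-methoxynaphthalen-1-yl]-8-methoxy-3,4-dihydronaphthalen-1(2H)-one F4.
- Aerobic dehydrogenation (Pd(OCOCF3)2, 2-(dimethylamino)pyridine, TsOH, O2, DMSO, 80 °C) gives 2-[3,4-bis(benzyloxy)-5-methoxynaphthalen-1-yl]-8-methoxynaphthalen-1-ol F5.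
- H2 over Pd/C frees the catechol and delivers 14.

**Step 9.** One of three hydroxyl groups has to be triflated selectively.
The fallback sets out from 14 and comes back at 21. It moves the selection from the O-sulfonylation to the oxidative addition.
- Excess Tf2O/pyridine gives the tris(triflate) 4-[8-methoxy-1-(trifluoromethylsulfonyloxy)naphthalen-2-yl]-8-methoxynaphthalene-1,2-diyl bis(trifluoromethanesulfonate) F6.
- Only the C2–OTf of unit B in F6 lacks a peri OMe neighbour.
- Site-selective Suzuki–Miyaura coupling uses 1.0 equiv of 19 (Pd(PPh3)4, K3PO4, dioxane, 85 °C). It gives 2-[4-(benzyloxy)-5-methoxynaphthalen-1-yl]-8-methoxy-4-[8-methoxy-1-(trifluoromethylsulfonyloxy)naphthalen-2-yl]naphthalen-1-yl trifluoromethanesulfonate F7.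
- KOH in MeOH/THF cleaves the two remaining S–O bonds and gives 2-[4-(benzyloxy)-5-methoxynaphthalen-1-yl]-4-(1-hydroxy-8-methoxynaphthalen-2-yl)-8-methoxynaphthalen-1-ol F8.
- H2 over Pd/C gives 21.

**Further compounds**
F1 | step 7 | [(8-methoxy-3,4-dihydronaphthalen-1-yl)oxy]trimethylsilane | COc1cccc2CCC=C(O[Si](C)(C)C)c12
F2 | step 7 | 2-(3,4-dihydroxy-5-methoxynaphthalen-1-yl)-8-methoxy-3,4-dihydronaphthalen-1(2H)-one (racemic) | COc1cccc2CCC(C(=O)c12)c3cc(O)c(O)c4c(OC)cccc34
F3 | step 8 | tert-butyl 2-[3,4-bis(benzyloxy)-5-methoxynaphthalen-1-yl]-8-methoxy-1-oxo-1,2,3,4-tetrahydronaphthalene-2-carboxylate (racemic) | CC(C)(C)OC(=O)C1(CCc2cccc(OC)c2C1=O)c3cc(OCc5ccccc5)c(OCc5ccccc5)c4c(OC)cccc34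
F4 | step 8 | 2-[3,4-bis(benzyloxy)-5-methoxynaphthalen-1-yl]-8-methoxy-3,4-dihydronaphthalen-1(2H)-one (racemic) | COc1cccc2CCC(C(=O)c12)c3cc(OCc5ccccc5)c(OCc5ccccc5)c4c(OC)cccc34
F5 | step 8 | 2-[3,4-bis(benzyloxy)-5-methoxynaphthalen-1-yl]-8-methoxynaphthalen-1-ol | COc1cccc2ccc(-c3cc(OCc5ccccc5)c(OCc5ccccc5)c4c(OC)cccc34)c(O)c12
F6 | step 9 | 4-[8-methoxy-1-(trifluoromethylsulfonyloxy)naphthalen-2-yl]-8-methoxynaphthalene-1,2-diyl bis(trifluoromethanesulfonate) | COc1cccc2ccc(-c3cc(OS(=O)(=O)C(F)(F)F)c(OS(=O)(=O)C(F)(F)F)c4c(OC)cccc34)c(OS(=O)(=O)C(F)(F)F)c12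
F7 | step 9 | 2-[4-(benzyloxy)-5-methoxynaphthalen-1-yl]-8-methoxy-4-[8-methoxy-1-(trifluoromethylsulfonyloxy)naphthalen-2-yl]naphthalen-1-yl trifluoromethanesulfonate | COc1cccc2ccc(-c3cc(-c4ccc(OCc6ccccc6)c5c(OC)cccc45)c(OS(=O)(=O)C(F)(F)F)c4c(OC)cccc34)c(OS(=O)(=O)C(F)(F)F)c12
F8 | step 9 | 2-[4-(benzyloxy)-5-methoxynaphthalen-1-yl]-4-(1-hydroxy-8-methoxynaphthalen-2-yl)-8-methoxynaphthalen-1-ol | COc1cccc2ccc(-c3cc(-c4ccc(OCc6ccccc6)c5c(OC)cccc45)c(O)c4c(OC)cccc34)c(O)c12
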